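**Plan**
- Locants: flavanone numbering O1–C8a for the dihydropyranone and the carbocycle fused to it; C1″ (OCH2), C2″ (CH on C5) and C3″ (CMe2 on C8) for the three-carbon bridge. Cuts, in order: O1–C8a (back to a C8a iodide and a C2 silyl ether), C4a–C5 (C8a=C4a becoming an alkyne), C4–C4a, C8–C8a, C8–CH3, C6–O, C2″–C1″.
- Enabling feature: C4a is both the α-carbon of the enone C8a=C4a–C4=O and the neighbour of the tertiary carbinol C5. The bicyclo[2.2.2]octene ring (C5, C6, C7, C8, C8a, C4a) is therefore the Baylis–Hillman-type adduct of an ynone on C8 with the C5 ketone of a 6-oxabicyclo[3.2.1]octane-4,8-dione (ring C5, C6, C7, C8, C3″, C2″ bridged by O–C1″).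
- Forward order: the cyclohexane ring comes with 2-methyldimedone; the oxolane (C5, C6, O, C1″, C2″) closes by oxidative etherification; the C2–C4 phenylpropanoyl chain is joined by acyl Sonogashira coupling; the bicyclo[2.2.2]octene closes in the iodide-triggered aldol; the dihydropyranone closes last.
- Stereochemistry: C2 comes from commercial ethyl (S)-3-hydroxy-3-phenylpropanoate; C2″ and C6 are tied cis by the bridge and made single-handed by resolution of the bicyclic dione; C8 is set by alkynylating the methyl-bearing enolate on the face away from the O–CH2 bridge; C5 is set by the tether in the key step.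

Key step: step 11

Remark: the dione enantiomer needed is (1R,5R); which SFC fraction that is would be settled by anomalous-dispersion X-ray analysis of the iodine-bearing key-step product made from a test sample. Atom labels in the Why lines are the target locants defined above.

Step 1
Reactants: 1 2,5,5-trimethylcyclohexane-1,3-dione (2-methyldimedone)
Product: 2 3-(2-methylpropoxy)-2,5,5-trimethylcyclohex-2-en-1-one
Conditions: i-BuOH, p-TsOH·H2O (cat.), toluene, reflux, Dean–Stark
Reagents that add atoms: 2-methylpropan-1-ol, CC(C)CO
Why: Acid-catalysed vinylogous esterification of a cyclic 1,3-dione, driven by azeotropic removal of water, opens a Stork–Danheiser-type α′-functionalisation, and the mirror symmetry of 1 allows only one enol ether.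

Step 2
Reactants: 2 3-(2-methylpropoxy)-2,5,5-trimethylcyclohex-2-en-1-one; 3 formaldehyde (monomer from thermally cracked paraformaldehyde)
Product: 5 rac-4-(hydroxymethyl)-2,5,5-trimethylcyclohexane-1,3-dione, via hydroxymethyl enol ether 4 (not isolated)
Conditions: LiN(i-Pr)2, THF, −78 °C; CH2O (g), −78 → −20 °C; then 2 M HCl, THF, rt
Reagents that add atoms: water, O
Why: Kinetic α′-deprotonation of the vinylogous ester and aldol addition of the enolate to monomeric formaldehyde should place C1″ next to the gem-dimethyl carbon, and the acidic work-up hydrolyses the enol ether to the 1,3-dione; C2″ is formed racemic and is resolved once it has become a bridgehead.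

Step 3
Reactants: 5 rac-4-(hydroxymethyl)-2,5,5-trimethylcyclohexane-1,3-dione
Product: 6 rac-(1R*,5R*)-2,2,5-trimethyl-6-oxabicyclo[3.2.1]octane-4,8-dione
Conditions: PhI(OAc)2, MeCN, 0 °C → rt
Reagents that add atoms: none
Why: Trivalent-iodine-mediated α-oxygenation of a 2-substituted 1,3-dicarbonyl compound (umpolung of the enol) makes C6 electrophilic, and the axial hydroxymethyl group should close the five-membered ether onto it with loss of iodobenzene; a 1,3-diaxial bridge can only form cis, so C6 is set relative to C2″.

Step 4
Reactants: 6 rac-(1R*,5R*)-2,2,5-trimethyl-6-oxabicyclo[3.2.1]octane-4,8-dione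
Product: 7 (1R,5R)-2,2,5-trimethyl-6-oxabicyclo[3.2.1]octane-4,8-dione
Conditions: preparative SFC, amylose tris(3,5-dimethylphenylcarbamate) stationary phase, CO2/i-PrOH, 35 °C
Reagents that add atoms: none
Why: Chromatographic resolution on a polysaccharide carbamate phase should separate the two rigid enantiomers, and because C2″ is a bridgehead that cannot enolise and C6 is quaternary the resolved material cannot racemise later.

Step 5
Reactants: 7 (1R,5R)-2,2,5-trimethyl-6-oxabicyclo[3.2.1]octane-4,8-dione
Product: 8 (1R,5R)-2,2,3,5-tetramethyl-6-oxabicyclo[3.2.1]octane-4,8-dione (mixture of epimers at the new methine)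
Conditions: LiN(SiMe3)2, THF, −78 °C; MeI, −78 → 0 °C
Reagents that add atoms: iodomethane, CI
Why: Kinetic enolate alkylation should methylate only C8, because the other α-carbons are bridgehead (Bredt's rule) or quaternary; the C8 configuration is left open since step 6 makes the carbon trigonal again.

Step 6
Reactants: 8 (1R,5R)-2,2,3,5-tetramethyl-6-oxabicyclo[3.2.1]octane-4,8-dione; 9 1-[(trimethylsilyl)ethynyl]-1,2-benziodoxol-3(1H)-one
Product: 10 (1R,3S,5S)-3-ethynyl-2,2,3,5-tetramethyl-6-oxabicyclo[3.2.1]octane-4,8-dione (ethynyl syn to the one-carbon ketone bridge)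
Conditions: KN(SiMe3)2, THF, −78 → 0 °C, recool to −78 °C; Bu4NF (THF, dried over 4 Å sieves), 9, −78 °C → rt
Reagents that add atoms: none
Why: Electrophilic α-alkynylation of a ketone enolate with an ethynylbenziodoxolone released by fluoride (conjugate addition to the alkynyl iodane, loss of 2-iodobenzoate, 1,2-hydrogen shift of the alkylidene carbene) should build the quaternary C8; the O–CH2 bridge lies under one face of the planar enolate, so attack should come from the face of the one-carbon ketone bridge (the usual exo preference of bicyclo[3.2.1]octane three-carbon bridges), placing ethynyl syn to C5 and methyl syn to the ether bridge.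

Step 7
Reactants: 11 ethyl (3S)-3-hydroxy-3-phenylpropanoate
Product: 12 ethyl (3S)-3-[(tert-butyldimethylsilyl)oxy]-3-phenylpropanoate
Conditions: TBSCl, imidazole, DMF, rt
Reagents that add atoms: tert-butyl(chloro)dimethylsilane, CC(C)(C)[Si](C)(C)Cl
Why: Imidazole-promoted silyl ether formation masks the C2 oxygen for the acylation and aldol chemistry and does not touch the stereocentre.

Step 8
Reactants: 12 ethyl (3S)-3-[(tert-butyldimethylsilyl)oxy]-3-phenylpropanoate
Product: 13 (3S)-3-[(tert-butyldimethylsilyl)oxy]-3-phenylpropanoic acid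
Conditions: LiOH·H2O, THF/MeOH/H2O, 0 °C → rt; then 1 M HCl to pH 4, 0 °C
Reagents that add atoms: lithium hydroxide, [Li+].[OH-]
Why: Mild saponification cleaves the ethyl ester without β-elimination of the silyloxy group, and the stereocentre is not α to the carbonyl so it cannot epimerise.

Step 9
Reactants: 13 (3S)-3-[(tert-butyldimethylsilyl)oxy]-3-phenylpropanoic acid
Product: 14 (3S)-3-[(tert-butyldimethylsilyl)oxy]-3-phenylpropanoyl chloride (used crude)
Conditions: 1-chloro-N,N,2-trimethylprop-1-en-1-amine, CH2Cl2, 0 °C → rt
Reagents that add atoms: 1-chloro-N,N,2-trimethylprop-1-en-1-amine, CC(C)=C(Cl)N(C)C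
Why: Acid chloride formation with the α-chloroenamine runs under neutral conditions and releases no HCl, so the benzylic silyl ether should survive.

Step 10
Reactants: 10 (1R,3S,5S)-3-ethynyl-2,2,3,5-tetramethyl-6-oxabicyclo[3.2.1]octane-4,8-dione; 14 (3S)-3-[(tert-butyldimethylsilyl)oxy]-3-phenylpropanoyl chloride
Product: 15 (1R,3R,5S)-3-[(5S)-5-[(tert-butyldimethylsilyl)oxy]-3-oxo-5-phenylpent-1-yn-1-yl]-2,2,3,5-tetramethyl-6-oxabicyclo[3.2.1]octane-4,8-dione (ynone; ring configuration unchanged from 10)
Conditions: PdCl2(PPh3)2 (2 mol %), CuI (4 mol %), Et3N, THF, rt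
Reagents that add atoms: none
Why: Acyl Sonogashira coupling (zerovalent palladium inserts into the C–Cl bond, the copper acetylide of 10 transmetalates, reductive elimination forms C4–C4a) works at room temperature under near-neutral conditions that leave both ring ketones, the silyl ether and every stereocentre untouched.

Step 11
Reactants: 15 ynone (as named in step 10)
Product: 16 tricyclic C8a-iodo enone: bicyclo[2.2.2]octene (C5, C6, C7, C8, C8a, C4a, C2″, C3″) with C5–OH, C6–CH3, C7=O, C8–CH3, C3″Me2 and the C6–O–C1″H2–C2″ oxolane, iodine on C8a and the (3S)-3-[(tert-butyldimethylsilyl)oxy]-3-phenylpropanoyl group on C4a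
Conditions: MgI2, CH2Cl2, 0 °C → rt; H2O work-up
Reagents that add atoms: magnesium iodide, [Mg+2].[I-].[I-]
Why: MgI2 activates the ynone carbonyl and delivers iodide to the β-carbon C8a, giving a magnesium β-iodoallenolate whose central carbon C4a adds to the C5 bridge ketone held across the boat-shaped six-membered ring, and aqueous work-up frees the tertiary alcohol. The closest known reaction type is the MgI2-promoted halo-aldol (β-iodo Morita–Baylis–Hillman) reaction of ynones with aldehydes and ketones, used here intramolecularly. The one ring that closes (C8, C8a, C4a, C5, C6, C7, completing the bicyclo[2.2.2]octene) forms by 6-exo-trig attack on the C5 carbonyl. The new stereocentre C5 is controlled by the tether: C4a can reach the carbonyl only from the face turned to the three-carbon bridge, so the hydroxyl ends syn to the ether bridge, and the ring fixes the alkene geometry with iodine cis to the acyl group. The step needs selection between the two ring ketones and freedom from enolate side reactions: attack on C7 would give a four-membered ring, and both ketones carry only bridgehead or quaternary α-carbons. The reach itself is secured by the C8 configuration from step 6, which places the alkyne syn to C5.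

Step 12
Reactants: 16 tricyclic C8a-iodo enone (C2 silyl ether)
Product: 17 tricyclic C8a-iodo enone with free C2–OH (C4a bears the (3S)-3-hydroxy-3-phenylpropanoyl group; ring as in 16)
Conditions: HF·pyridine, pyridine, THF, 0 °C → rt
Reagents that add atoms: none
Why: Fluoride-driven desilylation under buffered acidic conditions removes the silyl group without generating an alkoxide at C5 or C2, which avoids retro-aldol opening of the new ring or of the benzylic aldol unit.

Step 13
Reactants: 17 tricyclic C8a-iodo enone with free C2–OH
Product: 18 CNP0322161.1, the (2S)-2-phenyl-2,3-dihydropyran-4-one fused through C8a=C4a to the oxa-bridged bicyclo[2.2.2]octenone (5-OH, 6-CH3, 7-oxo, 8-CH3, 3″,3″-(CH3)2)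
Conditions: Et3N, DMAP (cat.), CH2Cl2, 0 °C → rt
Reagents that add atoms: none
Why: Intramolecular addition–elimination at a vinylogous acyl iodide (6-endo-trig oxa-conjugate addition of the C2 hydroxyl to C8a, then loss of iodide) should close the dihydropyranone under mild amine base; the C2–O bond is never broken, so the (S) centre is retained.

**Compound list**
1 | 2,5,5-trimethylcyclohexane-1,3-dione (2-methyldimedone) | CC1C(=O)CC(C)(C)CC1=O | starting material
2 | 3-(2-methylpropoxy)-2,5,5-trimethylcyclohex-2-en-1-one | CC1=C(OCC(C)C)CC(C)(C)CC1=O | intermediate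
3 | formaldehyde (from paraformaldehyde) | C=O | starting material
4 | rac-6-(hydroxymethyl)-3-(2-methylpropoxy)-2,5,5-trimethylcyclohex-2-en-1-one | CC1=C(OCC(C)C)CC(C)(C)C(CO)C1=O | intermediate
5 | rac-4-(hydroxymethyl)-2,5,5-trimethylcyclohexane-1,3-dione (drawn as the diketone; enolised in solution) | CC1C(=O)CC(C)(C)C(CO)C1=O | intermediate
6 | rac-(1R*,5R*)-2,2,5-trimethyl-6-oxabicyclo[3.2.1]octane-4,8-dione | CC1(C)C2COC(C)(C2=O)C(=O)C1 | intermediate
7 | (1R,5R)-2,2,5-trimethyl-6-oxabicyclo[3.2.1]octane-4,8-dione | CC1(C)[C@@H]2CO[C@@](C)(C2=O)C(=O)C1 | intermediate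
8 | (1R,5R)-2,2,3,5-tetramethyl-6-oxabicyclo[3.2.1]octane-4,8-dione (C3 epimers) | CC1(C)[C@@H]2CO[C@@](C)(C2=O)C(=O)C1C | intermediate
9 | 1-[(trimethylsilyl)ethynyl]-1,2-benziodoxol-3(1H)-one | O=C1OI(C#C[Si](C)(C)C)c2ccccc12 | starting material
10 | (1R,3S,5S)-3-ethynyl-2,2,3,5-tetramethyl-6-oxabicyclo[3.2.1]octane-4,8-dione | CC1(C)[C@@H]2CO[C@@](C)(C2=O)C(=O)[C@@]1(C)C#C | intermediate
11 | ethyl (3S)-3-hydroxy-3-phenylpropanoate | CCOC(=O)C[C@H](O)c1ccccc1 | starting material
12 | ethyl (3S)-3-[(tert-butyldimethylsilyl)oxy]-3-phenylpropanoate | CCOC(=O)C[C@H](O[Si](C)(C)C(C)(C)C)c1ccccc1 | intermediate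
13 | (3S)-3-[(tert-butyldimethylsilyl)oxy]-3-phenylpropanoic acid | OC(=O)C[C@H](O[Si](C)(C)C(C)(C)C)c1ccccc1 | intermediate
14 | (3S)-3-[(tert-butyldimethylsilyl)oxy]-3-phenylpropanoyl chloride | ClC(=O)C[C@H](O[Si](C)(C)C(C)(C)C)c1ccccc1 | intermediate
15 | (1R,3R,5S)-3-[(5S)-5-[(tert-butyldimethylsilyl)oxy]-3-oxo-5-phenylpent-1-yn-1-yl]-2,2,3,5-tetramethyl-6-oxabicyclo[3.2.1]octane-4,8-dione | CC1(C)[C@@H]2CO[C@@](C)(C2=O)C(=O)[C@@]1(C)C#CC(=O)C[C@H](O[Si](C)(C)C(C)(C)C)c1ccccc1 | intermediate
16 | tricyclic C8a-iodo enone with C5–OH and the (3S)-3-silyloxy-3-phenylpropanoyl group on C4a | CC1(C)[C@@H]2CO[C@]3(C)C(=O)[C@@]1(C)C(I)=C(C(=O)C[C@H](O[Si](C)(C)C(C)(C)C)c1ccccc1)[C@]23O | intermediate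
17 | tricyclic C8a-iodo enone with C5–OH and the (3S)-3-hydroxy-3-phenylpropanoyl group on C4a | CC1(C)[C@@H]2CO[C@]3(C)C(=O)[C@@]1(C)C(I)=C(C(=O)C[C@H](O)c1ccccc1)[C@]23O | intermediate
18 | CNP0322161.1 | CC1(C)[C@@H]2CO[C@]3(C)C(=O)[C@@]1(C)C1=C(C(=O)C[C@@H](c4ccccc4)O1)[C@]23O | target

**Count and risks**
Total step count: 13. Longest linear sequence: 10 steps (steps 1–6 and 10–13); steps 7–9 prepare the acyl fragment.

The three steps most likely to fail:

First, step 6. Enolisation of the crowded C8 methine may be slow, the iodane may be attacked from the ether-bridge face or at oxygen, and hydroxide carried in with the fluoride source could cleave the non-enolisable β-dione. The fallback sets out from 8 and returns at 10. The same potassium enolate would be trapped with monomeric formaldehyde 3, the smallest carbon electrophile, in an aldol reaction with the same facial preference, giving the hydroxymethyl ketone F1. Oxidation with Dess–Martin periodinane would give the quaternary keto aldehyde F2. One-carbon homologation with lithiated trimethylsilyldiazomethane at −78 °C (Colvin rearrangement, free of alkoxide that could deformylate the β-keto aldehyde) would then deliver 10.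

Second, step 11. The iodoallenolate may be protonated to an open-chain β-iodo enone before it closes the ring, the aldol may revert with loss of iodide back to the ynone, or the Lewis acid may strip the silyl ether. The fallback sets out from 15 and returns at 18, forming the same C4a–C5 bond from an alkenyl metal instead. HF·pyridine would give the hydroxy ynone F3. Catalytic AgOSO2CF3 in CH2Cl2 would close the dihydropyranone by 6-endo-dig oxa-conjugate addition, giving the 2-phenyl-2,3-dihydropyran-4-one F4, which carries the bicyclic dione on C8a. N-Iodosuccinimide would iodinate the enol-ether α-carbon C4a to give the iodo dihydropyranone F5. CrCl2 with catalytic NiCl2 in DMF (intramolecular Nozaki–Hiyama–Kishi addition of the alkenyl iodide to the C5 ketone, with facial control again from the tether) would then give 18 directly.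

Third, step 3. Intermolecular acetoxylation at C6 or oxidative coupling of the dione may outrun the bridging etherification, which must pass through a 1,3-diaxial geometry. The fallback sets out from 5 and returns at 6, separating halogenation from C–O bond formation. N-Bromosuccinimide in CH2Cl2 would brominate C6 to give the bromodione F6. AgOSO2CF3 with 2,6-lutidine would then pull off bromide while the hydroxymethyl group closes the ether (silver-assisted substitution of a tertiary α-bromo ketone).

Further compounds
F1 | step 6 | 3-(hydroxymethyl)-2,2,3,5-tetramethyl-6-oxabicyclo[3.2.1]octane-4,8-dione, CH2OH syn to the ketone bridge, ring configuration as in 10 | CC1(C)[C@@H]2CO[C@@](C)(C2=O)C(=O)[C@@]1(C)CO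
F2 | step 6 | 2,2,3,5-tetramethyl-4,8-dioxo-6-oxabicyclo[3.2.1]octane-3-carbaldehyde, ring configuration as in 10 | CC1(C)[C@@H]2CO[C@@](C)(C2=O)C(=O)[C@@]1(C)C=O
F3 | step 11 | ynone 15 with free (5S)-hydroxyl | CC1(C)[C@@H]2CO[C@@](C)(C2=O)C(=O)[C@@]1(C)C#CC(=O)C[C@H](O)c1ccccc1
F4 | step 11 | (2S)-2-phenyl-2,3-dihydropyran-4-one carrying the bicyclic dione (C8) on C8a | CC1(C)[C@@H]2CO[C@@](C)(C2=O)C(=O)[C@@]1(C)C1=CC(=O)C[C@@H](c2ccccc2)O1
F5 | step 11 | C4a-iodo derivative of F4 | CC1(C)[C@@H]2CO[C@@](C)(C2=O)C(=O)[C@@]1(C)C1=C(I)C(=O)C[C@@H](c2ccccc2)O1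
F6 | step 3 | rac-2-bromo-4-(hydroxymethyl)-2,5,5-trimethylcyclohexane-1,3-dione | CC1(Br)C(=O)CC(C)(C)C(CO)C1=O
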